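**Plan**

1. Numbering: ring carbons C1–C15 follow their order in the target SMILES: C1 (CHOMe), C2, C3, C4 (CH–iPr), C5, C6, C7, C8 (C–Me), C9, C10, C11 (C(Me)OH), C12 (CHOH), C13, C14 (CHBr), C15 (bridge CH2). Ring A = C8-C9-C11-C12-C13-C14, ring B = C5-C6-C7-C8-C9-C10, norbornane = C1-C2-C3-C4-C5-C10 bridged by C15.
2. Retrosynthetic cuts, in order: C14–Br (from vinyl bromide, from ketone); the C11/C12 diol (from the epoxide of C11=C12); C1–OMe (from C1–B); C5–C10 and C1–C2 (intramolecular Diels–Alder of a C8-tethered 1-alkyl-2-isopropylcyclopentadiene with an (E)-C10=C1 alkenylboronate); C8–C7 and C8–CH3 (enolate alkylations); last C9–C11 and C12–C13, which open ring A to propanal and methyl (E)-4-oxopent-2-enoate.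
3. Enabling feature: in ring A, C14 (the CHBr carbon, a latent ketone) and C12 (the CHOH carbon, a latent aldehyde) stand 1,5 through C8–C9–C11, with C13 between them and C10 as an ester carbon on C9. One amine-catalysed Michael addition (C9–C11) and aldol condensation (C12–C13) therefore builds ring A with every later handle in place.
4. Forward order: ring A (step 1); quaternary C8 (steps 2 and 6, side chain from steps 3–5); ketal with C11=C12 and free cyclopentadiene; aldehyde; alkenylboronate; Diels–Alder closing ring B and both norbornene rings at once; then C1–OMe, C3=C4 reduction, ring A diol, C14 bromide.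
5. Stereochemistry: C9 from the aminocatalyst; C8 by alkylation anti to the C9 ester; C5, C10, C2 and C1 relayed from C8/C9 through the chair-like, exo-tethered Diels–Alder transition state and the (E)-alkene; C4 by exo delivery of hydrogen; C11/C12 by trans-diaxial epoxide opening; C14 by axial hydrogen-atom delivery.

Key step: step 1

Remark: the (S)-catalyst is assumed to give the syn Michael adduct with (S)-C9, as it does with nitroalkenes; only C9 of 4 matters later, because C11 becomes sp2 in step 7.

**Route**

Step 1
Reactants: 1 propanal; 2 methyl (E)-4-oxopent-2-enoate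
Product: 4 methyl (1S,2S)-2-methyl-5-oxocyclohex-3-ene-1-carboxylate, via keto aldehyde 3 (not isolated)
Conditions: (S)-α,α-diphenylprolinol trimethylsilyl ether (10 mol %), PhCO2H (10 mol %), toluene, 0 °C → rt; then pTsOH·H2O (0.3 equiv), 60 °C
Reagents that add atoms: none
Why: The amine condenses with propanal to an (E)-enamine whose C11 adds to C9 of 2 (β to the ketone, α to the ester) through an open synclinal transition state, and hydrolysis gives keto aldehyde 3; on acidification the methyl-ketone enol (C13) attacks the aldehyde carbon C12 and water is lost to give the conjugated enone. The closest known reaction type is the amine-catalysed Michael addition of aldehydes to enones or nitroalkenes followed by aldol condensation (organocatalytic Robinson-type annulation to 4-substituted cyclohexenones). Ring A closes by a 6-(enolendo)-exo-trig aldol addition, the only closure open to 3 because every other enol/carbonyl pairing would give a four-membered ring. C9 is set by the face of the acceptor that meets the shielded enamine (syn adduct, (S)-C9 expected with the (S)-catalyst); C11 is set by the enamine face and is erased later, so the minor anti adduct, which carries the wrong C9, is removed as the cis diastereomer of 4. The step needs regioselectivity for attack β to the ketone, which the stronger acceptor character of the ketone should secure, and enamine formation at the aldehyde and not at the methyl ketone, which the much faster condensation of the hindered secondary amine with the aldehyde should secure.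

Step 2
Reactants: 4 methyl (1S,2S)-2-methyl-5-oxocyclohex-3-ene-1-carboxylate
Product: 5 methyl (1R,2S)-2,6-dimethyl-5-oxocyclohex-3-ene-1-carboxylate (C6 epimers)
Conditions: LiN(iPr)2, THF, −78 °C; MeI, −78 → −40 °C
Reagents that add atoms: iodomethane (CI)
Why: Kinetic deprotonation of the enone at the α′ carbon (C8) gives the cross-conjugated enolate, which is methylated by SN2 enolate alkylation; the configuration at C8 is of no consequence because C8 is enolised again in step 6.

Step 3
Reactants: 6 3-methylbut-1-yne
Product: 7 2-(propan-2-yl)cyclopent-2-en-1-one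
Conditions: Co2(CO)8, CH2Cl2, rt; then ethylene (balloon), N-methylmorpholine N-oxide, rt
Reagents that add atoms: ethylene (C=C); carbon monoxide supplied by Co2(CO)8 ([C-]#[O+])
Why: Pauson–Khand reaction of the alkyne–Co2(CO)6 complex with ethylene and CO, in which the substituent of a terminal alkyne ends α to the carbonyl, so that the ketone carbon (future C5) and the isopropyl-bearing carbon (future C4) are adjacent.

Step 4
Reactants: 7 2-(propan-2-yl)cyclopent-2-en-1-one
Product: 8 rac-1-ethenyl-2-(propan-2-yl)cyclopent-2-en-1-ol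
Conditions: CH2=CHMgBr, CeCl3, THF, −78 °C
Reagents that add atoms: vinylmagnesium bromide (C=C[Mg]Br)
Why: CeCl3-promoted 1,2-addition of the vinyl Grignard reagent to the enone carbonyl gives the tertiary bis-allylic alcohol, whose racemic carbinol centre is destroyed in step 5.

Step 5
Reactants: 8 rac-1-ethenyl-2-(propan-2-yl)cyclopent-2-en-1-ol
Product: 9 (5E)-5-(2-bromoethylidene)-1-(propan-2-yl)cyclopent-1-ene
Conditions: PBr3, pyridine (cat.), Et2O, −20 → 0 °C; used at once
Reagents that add atoms: phosphorus tribromide (BrP(Br)Br)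
Why: Allylic transposition (SN2′-type bromination) of a tertiary vinyl carbinol, as with linalool-type alcohols, should give the conjugated primary dienyl bromide, the (E)-geometry placing CH2Br away from the isopropyl-bearing ring carbon.

Step 6
Reactants: 5 methyl (1R,2S)-2,6-dimethyl-5-oxocyclohex-3-ene-1-carboxylate; 9 (5E)-5-(2-bromoethylidene)-1-(propan-2-yl)cyclopent-1-ene
Product: 10 methyl (1R,2S,6S)-2,6-dimethyl-5-oxo-6-{(2E)-2-[2-(propan-2-yl)cyclopent-2-en-1-ylidene]ethyl}cyclohex-3-ene-1-carboxylate
Conditions: LiN(iPr)2, THF, −78 °C; 9, DMPU, −78 → −20 °C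
Reagents that add atoms: none
Why: Enolate alkylation of the kinetic α′-enolate with the reactive allylic bromide should occur anti to the adjacent C9 ester, which A(1,2) strain with the C8 methyl holds pseudo-axial, so that C8 becomes quaternary with C7 trans to C10 (the usual trans-2,3 outcome for 3-substituted 2-methylcyclohexanone enolates).

Step 7
Reactants: 10 methyl (1R,2S,6S)-2,6-dimethyl-5-oxo-6-{(2E)-2-[2-(propan-2-yl)cyclopent-2-en-1-ylidene]ethyl}cyclohex-3-ene-1-carboxylate
Product: 11 methyl (6S,7R)-6,8-dimethyl-6-{2-[2-(propan-2-yl)cyclopenta-1,3-dien-1-yl]ethyl}-1,4-dioxaspiro[4.5]dec-8-ene-7-carboxylate (cyclopentadiene drawn as one of its equilibrating 1,5-H shift isomers)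
Conditions: HOCH2CH2OH, HC(OEt)3, pTsOH·H2O (cat.), CH2Cl2, rt; product kept cold
Reagents that add atoms: ethylene glycol (OCCO)
Why: Acid-catalysed dioxolane formation of an enone runs through the dienol ether and gives the β,γ-unsaturated ketal (C11=C12, as in the classical conversion of a 4-en-3-one into a 5-ene 3-ketal), which masks the enone as a dienophile and erases C11, while the same acid should move the exocyclic side-chain diene through its allyl cation into the ring to give the cyclopentadiene.

Step 8
Reactants: 11 methyl (6S,7R)-6,8-dimethyl-6-{2-[2-(propan-2-yl)cyclopenta-1,3-dien-1-yl]ethyl}-1,4-dioxaspiro[4.5]dec-8-ene-7-carboxylate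
Product: 12 (6S,7R)-6,8-dimethyl-6-{2-[2-(propan-2-yl)cyclopenta-1,3-dien-1-yl]ethyl}-1,4-dioxaspiro[4.5]dec-8-ene-7-carbaldehyde
Conditions: iBu2AlH, CH2Cl2, −78 °C; aq. potassium sodium tartrate; used crude
Reagents that add atoms: none
Why: Partial reduction of the hindered ester stops at the aluminium hemiacetal, which gives the aldehyde on work-up; the β,γ-unsaturated aldehyde is not purified so that C9 is not epimerised and C11=C12 does not move into conjugation.

Step 9
Reactants: 12 (6S,7R)-6,8-dimethyl-6-{2-[2-(propan-2-yl)cyclopenta-1,3-dien-1-yl]ethyl}-1,4-dioxaspiro[4.5]dec-8-ene-7-carbaldehyde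
Product: 13 2-[(E)-2-{(6S,7R)-6,8-dimethyl-6-[2-(2-(propan-2-yl)cyclopenta-1,3-dien-1-yl)ethyl]-1,4-dioxaspiro[4.5]dec-8-en-7-yl}ethenyl]-4,4,5,5-tetramethyl-1,3,2-dioxaborolane
Conditions: CrCl2, Cl2CHB(pin), LiI, THF, rt
Reagents that add atoms: 2-(dichloromethyl)-4,4,5,5-tetramethyl-1,3,2-dioxaborolane (ClC(Cl)B1OC(C)(C)C(C)(C)O1)
Why: Takai-type olefination, in which the geminal dichromium reagent adds to the aldehyde and eliminates to the (E)-alkenylboronate without base, so that C9 and the skipped diene are left alone.

Step 10
Reactants: 13 the (E)-alkenylboronate of step 9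
Product: 14 Diels–Alder adduct (tetracyclic pinacol boronate; boron endo on C1; C9 exo on C10; C3=C4 bearing isopropyl on C4; C11=C12; dioxolane at C14)
Conditions: toluene (0.01 M), 2,6-di-tert-butyl-4-methylphenol (cat.), 140 °C, sealed tube
Reagents that add atoms: none
Why: Intramolecular Diels–Alder reaction of the cyclopentadiene tautomer whose diene termini are C5 and C2 with the (E)-alkenylboronate closes ring B and both norbornene rings; the four-atom tether anchored on C5 should hold C9 exo on C10 (an endo C9 would need a ring B torsion angle near 80° about the forming C5–C10 bond), the (E)-alkene then places boron endo on C1, and the chair-like tether with C7 and C10 equatorial on ring A fixes which faces combine, setting C5, C10, C2 and C1.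

Step 11
Reactants: 14 Diels–Alder adduct (pinacol boronate)
Product: 15 endo C1 alcohol of the tetracyclic diene ketal
Conditions: H2O2, NaOH, THF/H2O, 0 °C → rt
Reagents that add atoms: hydrogen peroxide (OO)
Why: Oxidation of the secondary alkylboronate by hydroperoxide, with 1,2-shift of carbon from boron to oxygen and retention, gives the endo alcohol at C1.

Step 12
Reactants: 15 endo C1 alcohol
Product: 16 C1 methyl ether of the tetracyclic diene ketal
Conditions: NaH, MeI, THF/DMF, 0 °C → rt
Reagents that add atoms: iodomethane (CI)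
Why: Williamson etherification of the sodium alkoxide; no stereocentre is touched.

Step 13
Reactants: 16 C1 methyl ether
Product: 17 3,4-dihydro compound (isopropyl endo on C4; C11=C12 kept)
Conditions: 2-nitrobenzenesulfonohydrazide, Et3N, CH2Cl2, rt
Reagents that add atoms: none
Why: Diimide reduction transfers two hydrogens suprafacially, far faster to the strained norbornene than to the trisubstituted cyclohexene, and from the open exo face, which should place isopropyl endo at C4.

Step 14
Reactants: 17 3,4-dihydro compound
Product: 18 11,12-epoxide (oxygen on the face anti to the C8 methyl)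
Conditions: mCPBA, NaHCO3, CH2Cl2, 0 °C
Reagents that add atoms: 3-chloroperbenzoic acid (OOC(=O)c1cccc(Cl)c1)
Why: Prilezhaev epoxidation of the only remaining alkene, expected from the face anti to the axial C8 methyl that shields C11.

Step 15
Reactants: 18 11,12-epoxide
Product: 19 diol ketone (C11–OH and C12–OH trans-diaxial; ketone at C14)
Conditions: HClO4 (3% aq.), THF, rt
Reagents that add atoms: water (O)
Why: Acid-catalysed epoxide hydrolysis by trans-diaxial opening at the tertiary C11, where the electronic and the stereoelectronic preference agree, gives axial C11–OH and axial C12–OH, and the same acid hydrolyses the dioxolane.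

Step 16
Reactants: 19 diol ketone
Product: 21 vinyl bromide (C13=C14–Br), via silyl hydrazone 20 (not isolated)
Conditions: TBSNHNHTBS, Sc(OTf)3 (1 mol %), CHCl3, rt → 50 °C; then NBS, 2-tert-butyl-1,1,3,3-tetramethylguanidine, CH2Cl2, 0 °C
Reagents that add atoms: N-bromosuccinimide (BrN1C(=O)CCC1=O); 1,2-bis(tert-butyldimethylsilyl)hydrazine (CC(C)(C)[Si](C)(C)NN[Si](C)(C)C(C)(C)C; its atoms stay only in 20)
Why: Barton vinyl halide synthesis in its N-silyl hydrazone form, in which the Lewis-acid condensation avoids base on the β-hydroxy ketone and bromination, loss of N2 and loss of the C13 proton give the vinyl bromide, the regiochemistry being fixed by the quaternary C8.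

Step 17
Reactants: 21 vinyl bromide
Product: 22 target (CNP0130529.1)
Conditions: Mn(dpm)3 (10 mol %), PhSiH3, tBuOOH, iPrOH, rt
Reagents that add atoms: none
Why: Metal-hydride hydrogen-atom-transfer hydrogenation, which tolerates haloalkenes: H adds to C13, and the α-bromo radical at C14 should take the second hydrogen from the axial direction, anti to the axial C8 methyl, leaving bromine equatorial.

**Compound list**

1 | propanal | CCC=O | starting material
2 | methyl (E)-4-oxopent-2-enoate | COC(=O)/C=C/C(C)=O | starting material
3 | methyl (2S,3R)-3-methyl-4-oxo-2-(2-oxopropyl)butanoate | COC(=O)[C@@H](CC(C)=O)[C@@H](C)C=O | intermediate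
4 | methyl (1S,2S)-2-methyl-5-oxocyclohex-3-ene-1-carboxylate | COC(=O)[C@@H]1[C@@H](C)C=CC(=O)C1 | intermediate
5 | methyl (1R,2S)-2,6-dimethyl-5-oxocyclohex-3-ene-1-carboxylate, C6 epimers | COC(=O)[C@@H]1[C@@H](C)C=CC(=O)C1C | intermediate
6 | 3-methylbut-1-yne | CC(C)C#C | starting material
7 | 2-(propan-2-yl)cyclopent-2-en-1-one | CC(C)C1=CCCC1=O | intermediate
8 | rac-1-ethenyl-2-(propan-2-yl)cyclopent-2-en-1-ol | CC(C)C1=CCCC1(O)C=C | intermediate
9 | (5E)-5-(2-bromoethylidene)-1-(propan-2-yl)cyclopent-1-ene | BrC/C=C1\CCC=C1C(C)C | intermediate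
10 | methyl (1R,2S,6S)-2,6-dimethyl-5-oxo-6-{(2E)-2-[2-(propan-2-yl)cyclopent-2-en-1-ylidene]ethyl}cyclohex-3-ene-1-carboxylate | COC(=O)[C@@H]1[C@@H](C)C=CC(=O)[C@@]1(C)C/C=C2\CCC=C2C(C)C | intermediate
11 | methyl (6S,7R)-6,8-dimethyl-6-{2-[2-(propan-2-yl)cyclopenta-1,3-dien-1-yl]ethyl}-1,4-dioxaspiro[4.5]dec-8-ene-7-carboxylate | CC(C)C1=C(CC[C@@]2(C)[C@H](C(=O)OC)C(C)=CCC23OCCO3)CC=C1 | intermediate
12 | (6S,7R)-6,8-dimethyl-6-{2-[2-(propan-2-yl)cyclopenta-1,3-dien-1-yl]ethyl}-1,4-dioxaspiro[4.5]dec-8-ene-7-carbaldehyde | CC(C)C1=C(CC[C@@]2(C)[C@H](C=O)C(C)=CCC23OCCO3)CC=C1 | intermediate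
13 | (E)-alkenyl pinacol boronate of 12 (C10=C1–B) | CC(C)C1=C(CC[C@@]2(C)[C@H](/C=C/B3OC(C)(C)C(C)(C)O3)C(C)=CCC24OCCO4)CC=C1 | intermediate
14 | Diels–Alder adduct, tetracyclic pinacol boronate (B endo on C1; C9 exo on C10; C3=C4; C11=C12; C14 dioxolane) | CC1(C)OB(OC1(C)C)[C@H]2[C@H]3C=C(C(C)C)[C@]4(CC[C@@]5(C)[C@H]([C@H]24)C(C)=CCC56OCCO6)C3 | intermediate
15 | endo C1 alcohol | O[C@H]1[C@H]2C=C(C(C)C)[C@]3(CC[C@@]4(C)[C@H]([C@H]13)C(C)=CCC45OCCO5)C2 | intermediate
16 | C1 methyl ether | CO[C@H]1[C@H]2C=C(C(C)C)[C@]3(CC[C@@]4(C)[C@H]([C@H]13)C(C)=CCC45OCCO5)C2 | intermediate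
17 | 3,4-dihydro compound (isopropyl endo) | CO[C@H]1[C@H]2C[C@@H](C(C)C)[C@]3(CC[C@@]4(C)[C@H]([C@H]13)C(C)=CCC45OCCO5)C2 | intermediate
18 | 11,12-epoxide | CO[C@H]1[C@H]2C[C@@H](C(C)C)[C@]3(CC[C@@]4(C)[C@H]([C@H]13)[C@@]5(C)O[C@H]5CC46OCCO6)C2 | intermediate
19 | diol ketone | CO[C@H]1[C@H]2C[C@@H](C(C)C)[C@]3(CC[C@@]4(C)[C@H]([C@H]13)[C@](C)(O)[C@@H](O)CC4=O)C2 | intermediate
20 | N-(tert-butyldimethylsilyl)hydrazone of 19 | CO[C@H]1[C@H]2C[C@@H](C(C)C)[C@]3(CC[C@@]4(C)[C@H]([C@H]13)[C@](C)(O)[C@@H](O)CC4=NN[Si](C)(C)C(C)(C)C)C2 | intermediate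
21 | vinyl bromide (C13=C14–Br) | CO[C@H]1[C@H]2C[C@@H](C(C)C)[C@]3(CC[C@@]4(C)[C@H]([C@H]13)[C@](C)(O)[C@@H](O)C=C4Br)C2 | intermediate
22 | CNP0130529.1 | CO[C@H]1[C@H]2C[C@@H](C(C)C)[C@]3(CC[C@@]4(C)[C@H]([C@H]13)[C@](C)(O)[C@@H](O)C[C@@H]4Br)C2 | target

**Count**

Total: 17 steps. Longest linear sequence: 15 steps (steps 3–17, from 3-methylbut-1-yne 6 through the side chain; the ring A branch, steps 1 and 2, joins at step 6).

**Steps most likely to fail**

Step 10 (intramolecular Diels–Alder). The cycloaddition onto the only weakly activated alkenylboronate may be slower than intermolecular dimerisation of the cyclopentadiene or than addition to C11=C12. The fallback changes the dienophile to a nitroalkene and sets out from aldehyde 12. A Henry reaction with nitromethane (cat. tetramethylguanidine, 0 °C) gives the nitro alcohol F1, which MsCl/Et3N dehydrates to the (E)-nitroalkene F2. This should cyclise at 40–60 °C to the endo-nitro cycloadduct F3. A buffered Nef reaction (TiCl3, NH4OAc, aq. THF) gives the C1 ketone F4, and NaBH4 in MeOH, which attacks the norbornenone from the exo face, gives the endo alcohol and so comes back to the route at 15.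

Step 6 (quaternisation of C8). The facial selectivity may be poor or reversed if the pseudo-axial C11 methyl on the opposite face outweighs the adjacent C9 ester. The fallback inverts the order of the two alkylations, so that methyl instead of the side chain is delivered last on the face the electrophile prefers. It sets out from enone 4: LiN(iPr)2 and bromide 9 give the mono-alkylated enone F5, and a second deprotonation followed by MeI comes back at 10.

Step 7 (ketalisation with two double-bond shifts). Under protic acid the cyclopentadiene may oligomerise, or C11=C12 may move on into conjugation with the ester and erase C9. The fallback separates the three events and avoids the protic-acid ketalisation. It sets out from 10: KOtBu in tBuOH followed by a kinetic quench with AcOH gives the β,γ-unsaturated ketone F6. Me3SiOCH2CH2OSiMe3 with catalytic Me3SiOTf at −78 °C gives the ketal F7 with the side-chain diene intact. Brief treatment with catalytic camphorsulfonic acid in CH2Cl2 at 0 °C then moves only the side-chain diene into the ring and comes back at 11.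

**Further compounds**

F1 | step 10 | nitro alcohol from 12 and nitromethane (carbinol epimers) | CC(C)C1=C(CC[C@@]2(C)[C@H](C(O)C[N+](=O)[O-])C(C)=CCC23OCCO3)CC=C1
F2 | step 10 | (E)-nitroalkene (C10=C1–NO2) | CC(C)C1=C(CC[C@@]2(C)[C@H](/C=C/[N+](=O)[O-])C(C)=CCC23OCCO3)CC=C1
F3 | step 10 | endo-nitro cycloadduct | [O-][N+](=O)[C@H]1[C@H]2C=C(C(C)C)[C@]3(CC[C@@]4(C)[C@H]([C@H]13)C(C)=CCC45OCCO5)C2
F4 | step 10 | C1 ketone of the tetracyclic diene ketal | O=C1[C@H]2C=C(C(C)C)[C@]3(CC[C@@]4(C)[C@H]([C@H]13)C(C)=CCC45OCCO5)C2
F5 | step 6 | mono-alkylated enone carrying the dienyl side chain at C8 (C8 epimers) | COC(=O)[C@@H]1[C@@H](C)C=CC(=O)C1C/C=C2\CCC=C2C(C)C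
F6 | step 7 | β,γ-unsaturated ketone (C11=C12) with exocyclic side-chain diene | COC(=O)[C@@H]1C(C)=CCC(=O)[C@@]1(C)C/C=C2\CCC=C2C(C)C
F7 | step 7 | dioxolane of F6 with exocyclic side-chain diene | COC(=O)[C@@H]1C(C)=CCC2(OCCO2)[C@@]1(C)C/C=C3\CCC=C3C(C)C
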